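**Retrosynthetic overview**
- The target comes from a late double asymmetric (Shi) epoxidation of the two E-trisubstituted alkenes of a bicyclo[9.3.1] trienone.
- Key step: that bicycle comes from a 14-membered cross-conjugated dienone by transannular 6-endo cyclisation of a tertiary radical (C15, released from a C–NO2 bond) onto the C1=C14 enone. This forms C1–C15 and splits the 14-membered ring into the six- and twelve-membered rings in one step.
- The macrocycle comes from an acyclic aldehyde by vinyl addition, oxidation and ring-closing metathesis (C13–C14, C14=C1). Ring order: 14-membered ring first, then the six- and twelve-membered rings together.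
- The acyclic aldehyde comes from a Negishi coupling (C6–C7) of a C7–C13 alkenyl iodide with a C1–C6 alkylzinc. C11–C15 and C12=C18 are installed by an organocatalytic Michael addition of 2-nitropropane to an enal followed by α-methylenation.
- Building blocks: (S)-2-vinyloxirane (C10 stereocentre), acetylide, crotonaldehyde, 2-nitropropane, but-3-yn-1-ol and allyl bromide; both E-alkenes come from zirconium-catalysed carboalumination.

Assumption: (S)-2-vinyloxirane is bought as the single enantiomer; atom labels follow verticillane numbering (C1/C11 bridgeheads, C2–C10 nine-carbon bridge, C12(=C18H2)–C13(=O)–C14 three-carbon bridge, C15 = CMe2 bridge).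

**Step 1**
Reactants: 1 (S)-2-vinyloxirane; 2 lithium acetylide–ethylenediamine complex
Product: 3 (R)-hex-1-en-5-yn-3-ol
Conditions: LiC≡CH·H2NCH2CH2NH2 (1.5 equiv), DMSO, 0 °C → rt; then H2O
Reagents that add atoms: none
Why: Epoxide alkynylation by SN2 attack of the acetylide at the unhindered terminal CH2 (no Lewis acid, so no allylic or SN2′ opening) leaves the stereocentre of 1 untouched, and it becomes C10 (R) of the target.

**Step 2**
Reactants: 3 (R)-hex-1-en-5-yn-3-ol
Product: 5 (3R,5E)-6-iodo-5-methylhexa-1,5-dien-3-ol, via alkenylalane 4 (not isolated)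
Conditions: Me3Al (3 equiv), Cp2ZrCl2 (0.25 equiv), CH2Cl2, 0 °C → rt; then I2, THF, −30 °C; aq. K2CO3
Reagents that add atoms: trimethylaluminium C[Al](C)C; iodine II
Why: Negishi zirconium-catalysed carboalumination adds Me and Al syn across the terminal alkyne (the vinyl group is inert) and iodinolysis with retention gives the E-alkenyl iodide that fixes the C7=C8 geometry.

**Step 3**
Reactants: 5 (3R,5E)-6-iodo-5-methylhexa-1,5-dien-3-ol
Product: 6 (3R,5E)-6-iodo-5-methylhexa-1,5-dien-3-yl acetate
Conditions: Ac2O, pyridine, DMAP (cat.), CH2Cl2, 0 °C → rt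
Reagents that add atoms: acetic anhydride CC(=O)OC(C)=O
Why: DMAP-catalysed O-acylation installs the C10 acetate of the target, which also protects the alcohol for the rest of the route.

**Step 4**
Reactants: 6 (3R,5E)-6-iodo-5-methylhexa-1,5-dien-3-yl acetate; 7 (E)-but-2-enal
Product: 8 (2E,4R,6E)-7-iodo-6-methyl-1-oxohepta-2,6-dien-4-yl acetate
Conditions: second-generation Hoveyda–Grubbs catalyst RuCl2(H2IMes)(=CH-C6H4-2-OiPr) (5 mol%), 7 (5 equiv), CH2Cl2, 40 °C
Reagents that add atoms: none
Why: Olefin cross-metathesis of the monosubstituted alkene with excess crotonaldehyde gives the E-enal, while the hindered trisubstituted iodoalkene does not react with the ruthenium carbene.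

**Step 5**
Reactants: 8 (2E,4R,6E)-7-iodo-6-methyl-1-oxohepta-2,6-dien-4-yl acetate; 9 2-nitropropane
Product: 11 (3S,4R,6E)-7-iodo-6-methyl-2-methylidene-3-(2-nitropropan-2-yl)-1-oxohept-6-en-4-yl acetate, via γ-nitro aldehyde 10 (not isolated)
Conditions: 9 (5 equiv), (R)-α,α-diphenylprolinol trimethylsilyl ether (20 mol%), PhCO2H (20 mol%), MeOH, rt; then (same flask, MeOH removed) 37% aq. CH2O, pyrrolidine (10 mol%), EtCO2H (10 mol%), iPrOH, 45 °C
Reagents that add atoms: formaldehyde C=O
Why: Hayashi–Jørgensen iminium-ion Michael addition, in which the (R)-catalyst shields one face of the E-iminium so the nitronate bonds to C11 from the face that gives the 10,11-syn relationship of the target (C11–C15 bond, C11 set by catalyst control), followed by amine-catalysed Mannich-type α-methylenation of the aldehyde that installs C18.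

**Step 6**
Reactants: 12 but-3-yn-1-ol; 13 allyl bromide
Product: 15 (3E)-3-methylhepta-3,6-dien-1-ol, via alkenylalane 14 (not isolated)
Conditions: Me3Al (3 equiv), Cp2ZrCl2 (0.25 equiv), CH2Cl2, rt; then 13, Pd(PPh3)4 (3 mol%), THF, rt; aq. K2CO3
Reagents that add atoms: trimethylaluminium C[Al](C)C
Why: Zirconium-catalysed syn-carboalumination followed by Negishi's palladium-catalysed coupling of the alkenylalane with the allylic bromide (retention at the alkenyl carbon) gives the skipped diene with the E-C3=C4 alkene and the C1–C2 bond already in place.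

**Step 7**
Reactants: 15 (3E)-3-methylhepta-3,6-dien-1-ol
Product: 16 (4E)-7-iodo-5-methylhepta-1,4-diene
Conditions: I2, PPh3, imidazole, CH2Cl2, 0 °C
Reagents that add atoms: iodine II
Why: Appel-type iodination of the primary alcohol under neutral conditions; no stereocentre is involved.

**Step 8**
Reactants: 16 (4E)-7-iodo-5-methylhepta-1,4-diene; 11 (3S,4R,6E)-7-iodo-6-methyl-2-methylidene-3-(2-nitropropan-2-yl)-1-oxohept-6-en-4-yl acetate
Product: 18 (3S,4R,6E,10E)-6,10-dimethyl-2-methylidene-3-(2-nitropropan-2-yl)-1-oxotetradeca-6,10,13-trien-4-yl acetate, via alkylzinc iodide 17 (not isolated)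
Conditions: 16, Zn dust, LiCl, THF, 40 °C; then 11, Pd(OAc)2 (2 mol%), SPhos (4 mol%), THF, rt
Reagents that add atoms: none
Why: Negishi sp3–sp2 cross-coupling, in which the alkylzinc iodide (direct zinc insertion) tolerates the aldehyde, nitro and acetate groups and couples with retention of the alkenyl iodide geometry, forming C6–C7 and the E-C7=C8 alkene.

**Step 9**
Reactants: 18 (3S,4R,6E,10E)-6,10-dimethyl-2-methylidene-3-(2-nitropropan-2-yl)-1-oxotetradeca-6,10,13-trien-4-yl acetate
Product: 19 (5S,6R,8E,12E)-3-hydroxy-8,12-dimethyl-4-methylidene-5-(2-nitropropan-2-yl)hexadeca-1,8,12,15-tetraen-6-yl acetate (both C3 epimers)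
Conditions: CH2=CHMgBr (1.2 equiv), THF, −78 °C; then H2O
Reagents that add atoms: vinylmagnesium bromide C=C[Mg]Br
Why: Grignard 1,2-addition to the enal carbonyl at −78 °C is much faster than attack on the acetate or the tertiary nitro group, and the new carbinol centre is removed in step 10, so its configuration does not matter.

**Step 10**
Reactants: 19 (5S,6R,8E,12E)-3-hydroxy-8,12-dimethyl-4-methylidene-5-(2-nitropropan-2-yl)hexadeca-1,8,12,15-tetraen-6-yl acetate
Product: 20 (5S,6R,8E,12E)-8,12-dimethyl-4-methylidene-5-(2-nitropropan-2-yl)-3-oxohexadeca-1,8,12,15-tetraen-6-yl acetate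
Conditions: Dess–Martin periodinane, CH2Cl2, 0 °C
Reagents that add atoms: none
Why: Dess–Martin oxidation of the bis-allylic alcohol gives the cross-conjugated divinyl ketone under mild, non-basic conditions that do not touch the acetate, nitro group or alkenes.

**Step 11**
Reactants: 20 (5S,6R,8E,12E)-8,12-dimethyl-4-methylidene-5-(2-nitropropan-2-yl)-3-oxohexadeca-1,8,12,15-tetraen-6-yl acetate
Product: 21 (1R,2S,5E,8E,12E)-9,13-dimethyl-3-methylidene-2-(2-nitropropan-2-yl)-4-oxocyclotetradeca-5,8,12-trien-1-yl acetate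
Conditions: second-generation Grubbs catalyst RuCl2(H2IMes)(PCy3)(=CHPh) (10 mol%), 1,4-benzoquinone (20 mol%), toluene (0.001 M), 80 °C
Reagents that add atoms: none
Why: Ring-closing metathesis between the terminal allyl alkene and the vinyl ketone closes the 14-membered ring as the E-enone (C14=C1), while the trisubstituted alkenes and the electron-poor 1,1-disubstituted alkene do not compete.

**Step 12**
Reactants: 21 (1R,2S,5E,8E,12E)-9,13-dimethyl-3-methylidene-2-(2-nitropropan-2-yl)-4-oxocyclotetradeca-5,8,12-trien-1-yl acetate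
Product: 22 (1R,3E,7E,10R,11R)-4,8,15,15-tetramethyl-12-methylidene-13-oxobicyclo[9.3.1]pentadeca-3,7-dien-10-yl acetate
Conditions: Bu3SnH (1.5 equiv, syringe pump, 8 h), AIBN (0.3 equiv), benzene (0.002 M), 80 °C
Reagents that add atoms: none
Why: Tin-hydride denitration of the tertiary nitroalkane (Ono) gives the nucleophilic C15 radical, which adds transannularly 6-endo to the enone β-carbon C1 (Giese addition; 5-exo attack at the α-carbon is polarity-mismatched); because C15 is anchored on C11 and the E-enone places C2 equatorial in a chair-like transition state, C2 and C10 end up cis, which sets C1 (R), and the α-keto radical at C14 is then quenched by Bu3SnH.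

**Step 13**
Reactants: 22 (1R,3E,7E,10R,11R)-4,8,15,15-tetramethyl-12-methylidene-13-oxobicyclo[9.3.1]pentadeca-3,7-dien-10-yl acetate
Product: 23 (1R,3S,4S,7S,8S,10R,11R)-10-acetoxy-3,4:7,8-diepoxyverticill-12(18)-en-13-one (target)
Conditions: L-fructose-derived Shi ketone (1,2:4,5-di-O-isopropylidene-β-L-erythro-2,3-hexodiulo-2,6-pyranose, 0.6 equiv), Oxone (2KHSO5·KHSO4·K2SO4), K2CO3, Bu4NHSO4, MeCN/CH2(OMe)2/aq. Na2B4O7 buffer (pH 10.5), 0 °C
Reagents that add atoms: potassium peroxymonosulfate [K+].[O-]S(=O)(=O)OO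
Why: Shi asymmetric epoxidation (chiral dioxirane, spiro transition state), in which the L-fructose-derived ketone gives the (S,S)-epoxide from each E-trisubstituted alkene (the D-ketone gives R,R), while the electron-poor enone alkene and the ketone are not oxidised.

**Compound list**
1 | (S)-2-vinyloxirane | C=C[C@H]1CO1 | starting material
2 | lithium acetylide–ethylenediamine complex | [Li+].[C-]#C.NCCN | starting material
3 | (R)-hex-1-en-5-yn-3-ol | C#CC[C@@H](O)C=C | intermediate
4 | (E)-alkenyl(dimethyl)alane of 3, as its O-dimethylaluminium alkoxide | C[Al](C)/C=C(\C)C[C@@H](O[Al](C)C)C=C | intermediate (not isolated)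
5 | (3R,5E)-6-iodo-5-methylhexa-1,5-dien-3-ol | I/C=C(\C)C[C@@H](O)C=C | intermediate
6 | (3R,5E)-6-iodo-5-methylhexa-1,5-dien-3-yl acetate | I/C=C(\C)C[C@@H](OC(C)=O)C=C | intermediate
7 | (E)-but-2-enal (crotonaldehyde) | C/C=C/C=O | starting material
8 | (2E,4R,6E)-7-iodo-6-methyl-1-oxohepta-2,6-dien-4-yl acetate | I/C=C(\C)C[C@@H](OC(C)=O)/C=C/C=O | intermediate
9 | 2-nitropropane | CC(C)[N+](=O)[O-] | starting material
10 | (3S,4R,6E)-7-iodo-6-methyl-3-(2-nitropropan-2-yl)-1-oxohept-6-en-4-yl acetate | I/C=C(\C)C[C@@H](OC(C)=O)[C@@H](CC=O)C(C)(C)[N+](=O)[O-] | intermediate (not isolated)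
11 | (3S,4R,6E)-7-iodo-6-methyl-2-methylidene-3-(2-nitropropan-2-yl)-1-oxohept-6-en-4-yl acetate | I/C=C(\C)C[C@@H](OC(C)=O)[C@@H](C(=C)C=O)C(C)(C)[N+](=O)[O-] | intermediate
12 | but-3-yn-1-ol | C#CCCO | starting material
13 | allyl bromide (3-bromoprop-1-ene) | C=CCBr | starting material
14 | (E)-alkenyl(dimethyl)alane of 12, as its O-dimethylaluminium alkoxide | C[Al](C)/C=C(\C)CCO[Al](C)C | intermediate (not isolated)
15 | (3E)-3-methylhepta-3,6-dien-1-ol | C=CC/C=C(\C)CCO | intermediate
16 | (4E)-7-iodo-5-methylhepta-1,4-diene | C=CC/C=C(\C)CCI | intermediate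
17 | [(3E)-3-methylhepta-3,6-dien-1-yl]zinc iodide | C=CC/C=C(\C)CC[Zn]I | intermediate (not isolated)
18 | (3S,4R,6E,10E)-6,10-dimethyl-2-methylidene-3-(2-nitropropan-2-yl)-1-oxotetradeca-6,10,13-trien-4-yl acetate | C=CC/C=C(\C)CC/C=C(\C)C[C@@H](OC(C)=O)[C@@H](C(=C)C=O)C(C)(C)[N+](=O)[O-] | intermediate
19 | (5S,6R,8E,12E)-3-hydroxy-8,12-dimethyl-4-methylidene-5-(2-nitropropan-2-yl)hexadeca-1,8,12,15-tetraen-6-yl acetate (C3 epimers) | C=CC/C=C(\C)CC/C=C(\C)C[C@@H](OC(C)=O)[C@@H](C(=C)C(O)C=C)C(C)(C)[N+](=O)[O-] | intermediate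
20 | (5S,6R,8E,12E)-8,12-dimethyl-4-methylidene-5-(2-nitropropan-2-yl)-3-oxohexadeca-1,8,12,15-tetraen-6-yl acetate | C=CC/C=C(\C)CC/C=C(\C)C[C@@H](OC(C)=O)[C@@H](C(=C)C(=O)C=C)C(C)(C)[N+](=O)[O-] | intermediate
21 | (1R,2S,5E,8E,12E)-9,13-dimethyl-3-methylidene-2-(2-nitropropan-2-yl)-4-oxocyclotetradeca-5,8,12-trien-1-yl acetate | C=C1C(=O)/C=C/C/C=C(\C)CC/C=C(\C)C[C@@H](OC(C)=O)[C@@H]1C(C)(C)[N+](=O)[O-] | intermediate
22 | (1R,3E,7E,10R,11R)-4,8,15,15-tetramethyl-12-methylidene-13-oxobicyclo[9.3.1]pentadeca-3,7-dien-10-yl acetate | C=C1C(=O)C[C@H]2C/C=C(\C)CC/C=C(\C)C[C@@H](OC(C)=O)[C@@H]1C2(C)C | intermediate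
23 | (1R,3S,4S,7S,8S,10R,11R)-10-acetoxy-3,4:7,8-diepoxyverticill-12(18)-en-13-one (CNP0339728.1) | C=C1C(=O)C[C@H]2C[C@@H]3O[C@@]3(C)CC[C@@H]3O[C@@]3(C)C[C@@H](OC(C)=O)[C@@H]1C2(C)C | target

**Step count**
Total: 13 steps. Longest linear sequence: 11 steps (steps 1–5, then 8–13); steps 6–7 form the side branch.

**Three steps most likely to fail**

Step 12 (transannular radical closure). The C15 radical may be reduced to an isopropyl group before it reaches C1, and tin radicals may reduce the two enones. The cis outcome at C1 is argued from the transition state, not proven.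
Fallback, setting out from 8 and coming back at 22: generate the same C15 radical by metal-hydride hydrogen-atom transfer to an isopropenyl group instead of C–NO2 cleavage.
- Iminium-catalysed conjugate addition of potassium isopropenyltrifluoroborate to 8 ((2R,5R)-5-benzyl-2-tert-butyl-3-methylimidazolidin-4-one, HF, DME; same facial sense as in step 5) gives (3S,4R,6E)-7-iodo-6-methyl-1-oxo-3-(prop-1-en-2-yl)hept-6-en-4-yl acetate F4.
- α-Methylenation as in step 5 gives (3R,4R,6E)-7-iodo-6-methyl-2-methylidene-1-oxo-3-(prop-1-en-2-yl)hept-6-en-4-yl acetate F5.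
- Negishi coupling with 17 gives (3R,4R,6E,10E)-6,10-dimethyl-2-methylidene-1-oxo-3-(prop-1-en-2-yl)tetradeca-6,10,13-trien-4-yl acetate F6.
- CH2=CHMgBr addition gives (5R,6R,8E,12E)-3-hydroxy-8,12-dimethyl-4-methylidene-5-(prop-1-en-2-yl)hexadeca-1,8,12,15-tetraen-6-yl acetate F7.
- Dess–Martin oxidation gives (5R,6R,8E,12E)-8,12-dimethyl-4-methylidene-3-oxo-5-(prop-1-en-2-yl)hexadeca-1,8,12,15-tetraen-6-yl acetate F8.
- Ring-closing metathesis gives (1R,2R,5E,8E,12E)-9,13-dimethyl-3-methylidene-4-oxo-2-(prop-1-en-2-yl)cyclotetradeca-5,8,12-trien-1-yl acetate F9.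
- Fe(acac)3/PhSiH3 (EtOH, 60 °C) then adds a hydrogen atom to the isopropenyl CH2, which reacts faster than the trisubstituted alkenes. The C15 radical closes onto C1 as in step 12, and the α-keto radical is reduced to the enolate and protonated, giving 22 with no tin hydride present.

Step 5 (Michael addition and methylenation). The hindered nitronate adds slowly to a γ-branched enal. Retro-Michael loss during methylenation and epimerisation of C10 through the dienamine are possible, and the catalyst may be mismatched with C10.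
Fallback, setting out from 6 and coming back at 11: build C11–C15 by Lewis-base allylic substitution on a Morita–Baylis–Hillman carbonate, with no iminium activation.
- Ozonolysis of the vinyl group of 6 (O3, CH2Cl2/pyridine, −78 °C, one equivalent; then Me2S) gives (2R,4E)-5-iodo-4-methyl-1-oxopent-4-en-2-yl acetate F1, which is used at once.
- Morita–Baylis–Hillman reaction with acrolein (DABCO) gives (4R,6E)-3-hydroxy-7-iodo-6-methyl-2-methylidene-1-oxohept-6-en-4-yl acetate F2 as a mixture of C3 epimers, which does not matter.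
- Boc2O/DMAP gives (4R,6E)-3-[(tert-butoxycarbonyl)oxy]-7-iodo-6-methyl-2-methylidene-1-oxohept-6-en-4-yl acetate F3.
- A cinchona-alkaloid Lewis base ((DHQD)2PHAL or its pseudo-enantiomer, chosen by which one matches the C10 bias) converts F3 through the allyl-ammonium ion, and 2-nitropropane 9 attacks C11 in an SN2′–SN2′ sequence with the methylidene retained, giving 11.

Step 13 (double epoxidation). The compact bicycle may expose only one face of each alkene, so the reagent cannot override the substrate and mixtures or the wrong epoxide face result.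
Fallback, setting out from 22 and coming back at 23: if the exposed face is the wrong one, deliver oxygen to the hidden face through the halohydrin.
- NBS in aqueous THF forms the bromonium ion on the exposed face and water opens it anti at the more substituted carbon, giving (1S,3R,4S,7R,8S,10R,11R)-3,7-dibromo-4,8-dihydroxy-4,8,15,15-tetramethyl-12-methylidene-13-oxobicyclo[9.3.1]pentadecan-10-yl acetate F10.
- DBU in CH2Cl2 then closes both epoxides with inversion at C3 and C7, giving 23 without touching the acetate.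
- If the exposed face turns out to be the correct one, a peracid on 22 is enough.

**Further compounds**
F1 | step 5 | (2R,4E)-5-iodo-4-methyl-1-oxopent-4-en-2-yl acetate | I/C=C(\C)C[C@@H](OC(C)=O)C=O
F2 | step 5 | (4R,6E)-3-hydroxy-7-iodo-6-methyl-2-methylidene-1-oxohept-6-en-4-yl acetate (C3 epimers) | I/C=C(\C)C[C@@H](OC(C)=O)C(O)C(=C)C=O
F3 | step 5 | (4R,6E)-3-[(tert-butoxycarbonyl)oxy]-7-iodo-6-methyl-2-methylidene-1-oxohept-6-en-4-yl acetate (C3 epimers) | I/C=C(\C)C[C@@H](OC(C)=O)C(OC(=O)OC(C)(C)C)C(=C)C=O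
F4 | step 12 | (3S,4R,6E)-7-iodo-6-methyl-1-oxo-3-(prop-1-en-2-yl)hept-6-en-4-yl acetate | I/C=C(\C)C[C@@H](OC(C)=O)[C@@H](CC=O)C(C)=C
F5 | step 12 | (3R,4R,6E)-7-iodo-6-methyl-2-methylidene-1-oxo-3-(prop-1-en-2-yl)hept-6-en-4-yl acetate | I/C=C(\C)C[C@@H](OC(C)=O)[C@@H](C(=C)C=O)C(C)=C
F6 | step 12 | (3R,4R,6E,10E)-6,10-dimethyl-2-methylidene-1-oxo-3-(prop-1-en-2-yl)tetradeca-6,10,13-trien-4-yl acetate | C=CC/C=C(\C)CC/C=C(\C)C[C@@H](OC(C)=O)[C@@H](C(=C)C=O)C(C)=C
F7 | step 12 | (5R,6R,8E,12E)-3-hydroxy-8,12-dimethyl-4-methylidene-5-(prop-1-en-2-yl)hexadeca-1,8,12,15-tetraen-6-yl acetate (C3 epimers) | C=CC/C=C(\C)CC/C=C(\C)C[C@@H](OC(C)=O)[C@@H](C(=C)C(O)C=C)C(C)=C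
F8 | step 12 | (5R,6R,8E,12E)-8,12-dimethyl-4-methylidene-3-oxo-5-(prop-1-en-2-yl)hexadeca-1,8,12,15-tetraen-6-yl acetate | C=CC/C=C(\C)CC/C=C(\C)C[C@@H](OC(C)=O)[C@@H](C(=C)C(=O)C=C)C(C)=C
F9 | step 12 | (1R,2R,5E,8E,12E)-9,13-dimethyl-3-methylidene-4-oxo-2-(prop-1-en-2-yl)cyclotetradeca-5,8,12-trien-1-yl acetate | C=C1C(=O)/C=C/C/C=C(\C)CC/C=C(\C)C[C@@H](OC(C)=O)[C@@H]1C(C)=C
F10 | step 13 | (1S,3R,4S,7R,8S,10R,11R)-3,7-dibromo-4,8-dihydroxy-4,8,15,15-tetramethyl-12-methylidene-13-oxobicyclo[9.3.1]pentadecan-10-yl acetate | C=C1C(=O)C[C@H]2C[C@@H](Br)[C@](O)(C)CC[C@@H](Br)[C@](O)(C)C[C@@H](OC(C)=O)[C@@H]1C2(C)C
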